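Ring labels: A = 4-hydroxy-2-methoxyphenyl, B = 4-hydroxyphenyl on the stereocentre C*, C = central resorcinol, D = ketone aryl; the chain is ring A–CaH2–CbH2–C*. The ring C hydroxyl ortho to C* and Ca are joined through C(aryl)–C(aryl)–C*–Cb, so an O–Ca bond would close a pyran: the left half is a 2,4-diarylchroman short of one bond. The key step builds that sacrificial chroman. A chiral phosphoric acid turns a racemic, ring C-brominated ring B/ring C ortho-hydroxybenzhydrol into an ortho-quinone methide, which adds the ring A vinylphenol and forms C*–Cb, O–Ca, the pyran and the C* configuration at once. Methylation, Heck coupling and hydrogenolysis of O–Ca finish.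

Key step: step 4

Remarks on the chemistry:
- The target stereocentre C* is (R). It corresponds to C4 of the (2S,4R)-cis-chroman 9, and its descriptor does not change when the O–Ca bond is cut.
- Assumption: the (R)-configured acid is taken to give the 4R product by analogy with the two-point hydrogen-bond model. Should the sense of induction prove opposite, the (S)-acid is used without other change.
- Compounds 1, 3, 6 and 11 are catalogue chemicals.
- Design of the precursor: the ring C bromine is the handle for the ring D chain and also blocks the ring carbon para to the ring C hydroxyl against self-alkylation. Every oxygen except the two that the catalyst must bind is benzylated, so one hydrogenation unmasks everything. The ring D chain is introduced with a stable allylic alcohol, which gives the saturated ketone directly and avoids a polymerisable aryl vinyl ketone.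

Step 1
Reactants: 1 5-bromo-2,4-dihydroxybenzaldehyde
Product: 2 4-(benzyloxy)-5-bromo-2-hydroxybenzaldehyde
Conditions: BnBr (1.05 equiv), NaHCO3 (1.5 equiv), MeCN, 80 °C
Reagents that add atoms: benzyl bromide, BrCc1ccccc1
Why: Williamson ether synthesis in which the weak base ionises only the 4-hydroxyl (acidified by the para-formyl and ortho-bromo groups), while the 2-hydroxyl stays locked in its hydrogen bond to the aldehyde, so mono-benzylation at O-4 should result.

Step 2
Reactants: 2 4-(benzyloxy)-5-bromo-2-hydroxybenzaldehyde; 3 1-(benzyloxy)-4-bromobenzene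
Product: 5 5-(benzyloxy)-2-{[4-(benzyloxy)phenyl](hydroxy)methyl}-4-bromophenol (racemic), via aryl Grignard reagent 4 (not isolated)
Conditions: 3 (2.6 equiv), Mg, THF, 50 °C; then 2, THF, 0 °C → rt; sat. aq NH4Cl; chromatography on Et3N-deactivated silica
Reagents that add atoms: none
Why: Grignard reagent formation followed by 1,2-addition to the aldehyde, in which the first equivalent of 4 only deprotonates the phenol, the second adds to the formyl group, the ring C bromide is inert to an aryl Grignard reagent in the absence of a transition metal, and the new carbinol centre forms racemic, which is harmless because it becomes planar in step 4.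

Step 3
Reactants: 6 4-(benzyloxy)-2-hydroxybenzaldehyde
Product: 7 5-(benzyloxy)-2-ethenylphenol (5-(benzyloxy)-2-vinylphenol)
Conditions: Ph3PCH3Br (2.5 equiv), KOtBu (2.5 equiv), THF, 0 °C → rt; sat. aq NH4Cl; stored cold and used promptly
Reagents that add atoms: methyltriphenylphosphonium bromide (as its ylide), C[P+](c1ccccc1)(c1ccccc1)c1ccccc1.[Br-]
Why: Wittig methylenation, run with excess ylide because one equivalent of base is taken up by the phenol; no stereocentre is formed.

Step 4
Reactants: 5 5-(benzyloxy)-2-{[4-(benzyloxy)phenyl](hydroxy)methyl}-4-bromophenol (racemic); 7 5-(benzyloxy)-2-ethenylphenol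
Product: 9 5-(benzyloxy)-2-[(2S,4R)-7-(benzyloxy)-4-[4-(benzyloxy)phenyl]-6-bromo-3,4-dihydro-2H-chromen-2-yl]phenol, via ortho-quinone methide 8 (not isolated)
Conditions: (R)-TRIP [(R)-3,3'-bis(2,4,6-triisopropylphenyl)-1,1'-binaphthyl-2,2'-diyl hydrogen phosphate] (10 mol%), 7 (1.3 equiv), 3 Å MS, toluene, 0 °C → rt
Reagents that add atoms: none
Why: The phosphoric acid protonates the benzylic hydroxyl of 5 and water leaves to give the planar ortho-quinone methide 8, so both enantiomers of the carbinol converge on one intermediate. The catalyst then holds 8 through a P–OH···O=C hydrogen bond and the phenol of 7 through O–H···O=P, and inside this assembly the CH2 terminus of the styrene adds to the exocyclic carbon of 8 (C*) while the ring C oxygen closes on the ring A benzylic carbon Ca, an asynchronous inverse-electron-demand oxa-[4+2] cycloaddition (oxa-Diels–Alder reaction) of the known type between acid-generated ortho-quinone methides and ortho-hydroxystyrenes. The six-membered pyran is closed by the cycloaddition itself (4π O=C–C=C* plus 2π Cb=Ca, in the stepwise limit a 6-exo-trig capture of the ring A-stabilised benzylic cation by oxygen). C4 (C*, R) is set by the chiral pocket of the catalyst, which exposes one face of the quinone methide carbon, and C2 (S) follows from the compact cis transition state with both aryl groups pseudo-equatorial and is of no consequence because step 8 erases it. The step needs face selectivity at C* and head-to-tail regiochemistry: the two-point hydrogen-bonded template should secure the first, and the polarisation of the alkene by the para-benzyloxy and ortho-hydroxy groups of ring A (nucleophilic CH2 terminus, cation-stabilising Ca) the second. Bromine blocks the most nucleophilic carbon of ring C against self-alkylation, and the benzylated oxygens of rings B and C rule out para-quinone methides.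

Step 5
Reactants: 9 5-(benzyloxy)-2-[(2S,4R)-7-(benzyloxy)-4-[4-(benzyloxy)phenyl]-6-bromo-3,4-dihydro-2H-chromen-2-yl]phenol
Product: 10 (2S,4R)-7-(benzyloxy)-2-[4-(benzyloxy)-2-methoxyphenyl]-4-[4-(benzyloxy)phenyl]-6-bromo-3,4-dihydro-2H-chromene
Conditions: MeI (1.5 equiv), K2CO3 (2 equiv), DMF, rt
Reagents that add atoms: iodomethane, CI
Why: Williamson O-methylation (SN2) of the only free phenol, kept at room temperature so that the phenoxide is alkylated before it can reopen the benzylic ether; both stereocentres are untouched.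

Step 6
Reactants: 11 4-(benzyloxy)benzaldehyde
Product: 12 1-[4-(benzyloxy)phenyl]prop-2-en-1-ol (racemic)
Conditions: CH2=CHMgBr (1.2 equiv), THF, 0 °C; sat. aq NH4Cl
Reagents that add atoms: vinylmagnesium bromide, C=C[Mg]Br
Why: Grignard 1,2-addition of a vinyl nucleophile to an aromatic aldehyde; the carbinol centre forms racemic and is destroyed when it becomes the ketone carbon in step 7.

Step 7
Reactants: 10 (2S,4R)-7-(benzyloxy)-2-[4-(benzyloxy)-2-methoxyphenyl]-4-[4-(benzyloxy)phenyl]-6-bromo-3,4-dihydro-2H-chromene; 12 1-[4-(benzyloxy)phenyl]prop-2-en-1-ol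
Product: 14 3-[(2S,4R)-7-(benzyloxy)-2-[4-(benzyloxy)-2-methoxyphenyl]-4-[4-(benzyloxy)phenyl]-3,4-dihydro-2H-chromen-6-yl]-1-[4-(benzyloxy)phenyl]propan-1-one, via enol 13 (not isolated)
Conditions: Pd(OAc)2 (5 mol%), P(t-Bu)3·HBF4 (10 mol%), Cy2NMe (2 equiv), 12 (1.5 equiv), 1,4-dioxane, 90 °C
Reagents that add atoms: none
Why: Mizoroki–Heck arylation of a secondary allylic alcohol, in which the bulky electron-rich phosphine lets zerovalent palladium insert into the electron-rich aryl bromide, the aryl group is delivered to the unsubstituted alkene terminus, β-hydride elimination toward the carbinol carbon gives enol 13, and tautomerisation gives the saturated ketone with C2 and C4 untouched.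

Step 8
Reactants: 14 3-[(2S,4R)-7-(benzyloxy)-2-[4-(benzyloxy)-2-methoxyphenyl]-4-[4-(benzyloxy)phenyl]-3,4-dihydro-2H-chromen-6-yl]-1-[4-(benzyloxy)phenyl]propan-1-one
Product: 16 3-{2,4-dihydroxy-5-[(1R)-1-(4-hydroxyphenyl)-3-(4-hydroxy-2-methoxyphenyl)propyl]phenyl}-1-(4-hydroxyphenyl)propan-1-one, via ring-closed tetraphenol 15 (not isolated)
Conditions: H2 (3 atm), 10% Pd/C, MeOH/EtOAc 1:1, rt → 40 °C, stopped when 15 is consumed
Reagents that add atoms: none
Why: Heterogeneous catalytic hydrogenolysis, in which the four benzyl ethers should cleave first (15) and then the O1–C2 bond, a secondary benzyl aryl ether made labile by the electron-rich ring A, is cut so that C2 becomes the CH2 group Ca and its configuration disappears, while C4 (C*, R), which carries no oxygen, and the slowly reducing 4-hydroxyaryl ketone are retained.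

Compound list
1 | 5-bromo-2,4-dihydroxybenzaldehyde | O=Cc1cc(Br)c(O)cc1O | starting material
2 | 4-(benzyloxy)-5-bromo-2-hydroxybenzaldehyde | O=Cc1cc(Br)c(OCc2ccccc2)cc1O | intermediate
3 | 1-(benzyloxy)-4-bromobenzene | Brc1ccc(OCc2ccccc2)cc1 | starting material
4 | [4-(benzyloxy)phenyl]magnesium bromide | Br[Mg]c1ccc(OCc2ccccc2)cc1 | intermediate
5 | 5-(benzyloxy)-2-{[4-(benzyloxy)phenyl](hydroxy)methyl}-4-bromophenol (racemic) | OC(c1ccc(OCc2ccccc2)cc1)c1cc(Br)c(OCc2ccccc2)cc1O | intermediate
6 | 4-(benzyloxy)-2-hydroxybenzaldehyde | O=Cc1ccc(OCc2ccccc2)cc1O | starting material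
7 | 5-(benzyloxy)-2-ethenylphenol | C=Cc1ccc(OCc2ccccc2)cc1O | intermediate
8 | 3-(benzyloxy)-6-{[4-(benzyloxy)phenyl]methylidene}-4-bromocyclohexa-2,4-dien-1-one (alkene geometry not defined) | O=C1C=C(OCc2ccccc2)C(Br)=CC1=Cc1ccc(OCc2ccccc2)cc1 | intermediate
9 | 5-(benzyloxy)-2-[(2S,4R)-7-(benzyloxy)-4-[4-(benzyloxy)phenyl]-6-bromo-3,4-dihydro-2H-chromen-2-yl]phenol (cis) | Oc1cc(OCc2ccccc2)ccc1[C@@H]1C[C@H](c2ccc(OCc3ccccc3)cc2)c2cc(Br)c(OCc3ccccc3)cc2O1 | intermediate
10 | (2S,4R)-7-(benzyloxy)-2-[4-(benzyloxy)-2-methoxyphenyl]-4-[4-(benzyloxy)phenyl]-6-bromo-3,4-dihydro-2H-chromene | COc1cc(OCc2ccccc2)ccc1[C@@H]1C[C@H](c2ccc(OCc3ccccc3)cc2)c2cc(Br)c(OCc3ccccc3)cc2O1 | intermediate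
11 | 4-(benzyloxy)benzaldehyde | O=Cc1ccc(OCc2ccccc2)cc1 | starting material
12 | 1-[4-(benzyloxy)phenyl]prop-2-en-1-ol (racemic) | C=CC(O)c1ccc(OCc2ccccc2)cc1 | intermediate
13 | 3-[(2S,4R)-7-(benzyloxy)-2-[4-(benzyloxy)-2-methoxyphenyl]-4-[4-(benzyloxy)phenyl]-3,4-dihydro-2H-chromen-6-yl]-1-[4-(benzyloxy)phenyl]prop-1-en-1-ol (alkene geometry not defined) | COc1cc(OCc2ccccc2)ccc1[C@@H]1C[C@H](c2ccc(OCc3ccccc3)cc2)c2cc(CC=C(O)c3ccc(OCc4ccccc4)cc3)c(OCc3ccccc3)cc2O1 | intermediate
14 | 3-[(2S,4R)-7-(benzyloxy)-2-[4-(benzyloxy)-2-methoxyphenyl]-4-[4-(benzyloxy)phenyl]-3,4-dihydro-2H-chromen-6-yl]-1-[4-(benzyloxy)phenyl]propan-1-one | COc1cc(OCc2ccccc2)ccc1[C@@H]1C[C@H](c2ccc(OCc3ccccc3)cc2)c2cc(CCC(=O)c3ccc(OCc4ccccc4)cc3)c(OCc3ccccc3)cc2O1 | intermediate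
15 | 3-[(2S,4R)-7-hydroxy-2-(4-hydroxy-2-methoxyphenyl)-4-(4-hydroxyphenyl)-3,4-dihydro-2H-chromen-6-yl]-1-(4-hydroxyphenyl)propan-1-one | COc1cc(O)ccc1[C@@H]1C[C@H](c2ccc(O)cc2)c2cc(CCC(=O)c3ccc(O)cc3)c(O)cc2O1 | intermediate
16 | 3-{2,4-dihydroxy-5-[(1R)-1-(4-hydroxyphenyl)-3-(4-hydroxy-2-methoxyphenyl)propyl]phenyl}-1-(4-hydroxyphenyl)propan-1-one | COc1cc(O)ccc1CC[C@H](c1ccc(O)cc1)c1cc(CCC(=O)c2ccc(O)cc2)c(O)cc1O | target

Total step count: 8
Longest linear sequence: 6 steps (steps 1, 2, 4, 5, 7, 8)

Steps most likely to fail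

Step 4. The two faces of the quinone methide carbon may be poorly discriminated with these heavily oxygenated partners. Enantiopurity may also erode through acid-induced reopening of the product, and the free ring carbon para to the hydroxyl of 7 may compete with the alkene terminus as the nucleophile. The fallback replaces asymmetric catalysis by resolution. It sets out from 5 (with 7): cycloaddition under an achiral acid (diphenyl phosphate, 10 mol%, toluene, rt) should give the racemic cis-chroman F1. Separation on a preparative chiral stationary phase (supercritical fluid chromatography) would supply the (2S,4R) enantiomer, and the route is rejoined at 9.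

Step 8. Hydrogenolysis may stall at the ring-closed stage because the O1–C2 bond is cleaved too slowly. Under the forcing that this then requires, the aryl ketone may be reduced further. The fallback opens the pyran before the ketone exists. It sets out from 10: ionic hydrogenation (Et3SiH, BF3·OEt2, CH2Cl2, −40 → 0 °C) through the ring A-stabilised benzylic cation should give the ring-opened bromophenol F2. The Heck/isomerisation coupling with 12 under the step 7 conditions (one further equivalent of base for the phenol) should then give the ring-opened ketone F3. A mild hydrogenation (H2, 1 atm, 10% Pd/C, EtOAc/MeOH, rt) has only three benzyl ethers left to remove and comes back to the route at 16.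

Step 7. Oxidative addition into the electron-rich, ortho-alkoxy aryl bromide may be slow, so that 12 isomerises to its propiophenone first, or β-hydride elimination may run toward the benzylic carbon. The fallback builds the chain by carbonyl chemistry. It sets out from 10: bromine–lithium exchange (n-BuLi, THF, −78 °C) and quenching with DMF should give the aldehyde F4. Claisen–Schmidt condensation with commercial 1-[4-(benzyloxy)phenyl]ethanone (KOH, EtOH/THF, rt) should give the (E)-chalcone F5. The step 8 conditions then also saturate the alkene, pass through 15 and come back to the route at 16.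

Further compounds
F1 | step 4 | racemic cis-chroman (1:1 mixture of 9 and its (2R,4S) enantiomer) | Oc1cc(OCc2ccccc2)ccc1[C@@H]1C[C@H](c2ccc(OCc3ccccc3)cc2)c2cc(Br)c(OCc3ccccc3)cc2O1.Oc1cc(OCc2ccccc2)ccc1[C@H]1C[C@@H](c2ccc(OCc3ccccc3)cc2)c2cc(Br)c(OCc3ccccc3)cc2O1
F2 | step 8 | 5-(benzyloxy)-2-{(1R)-3-[4-(benzyloxy)-2-methoxyphenyl]-1-[4-(benzyloxy)phenyl]propyl}-4-bromophenol | COc1cc(OCc2ccccc2)ccc1CC[C@H](c1ccc(OCc2ccccc2)cc1)c1cc(Br)c(OCc2ccccc2)cc1O
F3 | step 8 | 3-{2-(benzyloxy)-5-[(1R)-3-[4-(benzyloxy)-2-methoxyphenyl]-1-[4-(benzyloxy)phenyl]propyl]-4-hydroxyphenyl}-1-[4-(benzyloxy)phenyl]propan-1-one | COc1cc(OCc2ccccc2)ccc1CC[C@H](c1ccc(OCc2ccccc2)cc1)c1cc(CCC(=O)c2ccc(OCc3ccccc3)cc2)c(OCc2ccccc2)cc1O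
F4 | step 7 | (2S,4R)-7-(benzyloxy)-2-[4-(benzyloxy)-2-methoxyphenyl]-4-[4-(benzyloxy)phenyl]-3,4-dihydro-2H-chromene-6-carbaldehyde | COc1cc(OCc2ccccc2)ccc1[C@@H]1C[C@H](c2ccc(OCc3ccccc3)cc2)c2cc(C=O)c(OCc3ccccc3)cc2O1
F5 | step 7 | (2E)-3-[(2S,4R)-7-(benzyloxy)-2-[4-(benzyloxy)-2-methoxyphenyl]-4-[4-(benzyloxy)phenyl]-3,4-dihydro-2H-chromen-6-yl]-1-[4-(benzyloxy)phenyl]prop-2-en-1-one | COc1cc(OCc2ccccc2)ccc1[C@@H]1C[C@H](c2ccc(OCc3ccccc3)cc2)c2cc(/C=C/C(=O)c3ccc(OCc4ccccc4)cc3)c(OCc3ccccc3)cc2O1
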